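A one-step world, with J and D meeting on Z and no Q in the flask, ends at the equilibrium of the catalysed step.

    J + D + Z ⇌ J.D + Z, rate k1*[J]*[D]*[Z] forward; the back reaction follows from the equilibrium constant (K1 = 110 M⁻¹, k1 = 3830 M⁻² h⁻¹)
    J + Q → J.Q (k2 = 1.69 M⁻¹ h⁻¹)

the same everywhere: J 0.050 M; D 0.0600 M; Z 2.5 mM; time 20 d
- epsilon: Q 0.00600 M
- gamma: Q 0.0150 M
- eta: Q 0.0500 M
- beta: Q 0.150 M
- alpha: Q 0.500 M

- amount of J.D at the end, in percent of the J charged for epsilon, gamma, eta, beta, alpha, in this order
- the course of these numbers from the first flask to the last (hardly changes / rises, then falls / rises all the way / falls all the way / falls, then rises)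

- "hardly changes" means that all values lie within two and a half points (for a concentration: within two and a half percent of the largest)
- run time (epsilon): 20 d

- **The main step by itself.** Z stands on both sides of J + D + Z ⇌ J.D + Z, rate k1*[J]*[D]*[Z] forward; the back reaction follows from the equilibrium constant (K1 = 110 M⁻¹, k1 = 3830 M⁻² h⁻¹), so it stays out of the balance. Call x the c(J.D) at the end. The J left is c(J) charged minus x, the D left is c(D) charged minus x, and x over the product of these two equals 110 M⁻¹. This gives 0.0362 M, or 72.4 % of the J charged.

- **Adding the loss.** Q now takes J by J + Q → J.Q (k2 = 1.69 M⁻¹ h⁻¹). In epsilon, with concentrations held at their charge, J has a half-life of 0.050 d by the forward catalysed step and 2.8 d by the loss. The equilibrium should therefore keep pace while Q removes free J, and the 20 d allowed is longer than the loss half-life.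

- **What Q can take.** Each Q removes one J, and in epsilon c(Q) is below c(J), which makes Q the limiting reagent of the loss. In epsilon 0.0440 M of J, free or bound as J.D, remains once Q has taken its whole charge. This amount, c(J) charged minus c(Q) charged, is the pool. Put into the same balance in place of c(J) charged, it gives 0.0329 M of J.D, or 65.9 % of the J charged for epsilon, which is less than the one-step figure.

- **The other flasks.** More Q means a smaller pool, so the row falls. In eta the pool is 0 M, and in beta and alpha c(Q) exceeds c(J). There the pool points towards no J.D at all, but it does not tell how far the drain has come in 20 d, so this reckoning gives no figure for those flasks.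

- **Forecast and result.** The forecast gave 65.9 %, 54.7 %, 11.3 %, <0.001 % and 0 %, shape falls all the way, seeing the equilibrium as “a reservoir of free J, which Q drains irreversibly”. The simulation gives 65.9 %, 54.8 %, 11.6 %, 0.00601 % and 0 %, shape falls all the way.

The loss of J to J.Q is the main reason for the fall along the row: alpha without that step ends at 72.4 % of J.D instead of 0 %. In epsilon, with Q down to 0.00950 % of its charge at 20.0 d, the pool of 0.0440 M is 88.0 % of the J charged, shared between J at 22.1 % and J.D at 65.9 %. In gamma, with Q down to 0.115 %, the pool of 0.0350 M gives 54.7 % by the same balance, and the flask ends at 54.8 %.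

All constants are made up; the result is computed.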